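**Retrosynthetic overview**
- Last bond: C6–C7. It closes the ten-membered carbocycle and the α-methylene-γ-butyrolactone in one operation, by intramolecular addition of a 2-(methoxycarbonyl)allylchromium to the C6 enal. C7 was itself an aldehyde carbon and reacts as the β-carbanion (homoenolate-type) equivalent of an acrylate.
- C7–C11: vinylalumination of the C7 aldehyde with a methyl propiolate-derived α-aluminoacrylate, then allylic transposition to the bromide.
- C8 ester: Mitsunobu inversion of the sugar-derived C8 hydroxyl with isovaleric acid.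
- C1–C2 and the furanone ring: acetylide of (Z)-3-methylpent-2-en-4-yn-1-ol adds to the lactone carbonyl of 2-C-methyl-D-ribono-1,4-lactone; the tertiary C10 hydroxyl then closes the 3(2H)-furanone.
- Ring order: furanone first; carbocycle and γ-lactone together at the end. C9 and C10 come from the sugar, C8 by inversion, C6 and C7 from the ring closure.

Assumption: locants C1–C15 are the germacrane locants of the target (C1 ring ketone, C3 enol-ether carbon, C6 lactone carbinol, C8 ester carbinol, C9 free carbinol, C10 quaternary carbon, C12 lactone carbonyl, C13 exocyclic CH2); the sugar lactone (made industrially from D-fructose and lime) and the Z-enynol (vitamin A intermediate) are taken as purchasable.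

**Step 1**
Reactants: 1 2-C-methyl-D-ribono-1,4-lactone [(3R,4R,5R)-3,4-dihydroxy-5-(hydroxymethyl)-3-methyloxolan-2-one]
Product: 2 (3R,4R,5R)-3-hydroxy-3-methyl-4-(triethylsilyloxy)-5-[(triethylsilyloxy)methyl]oxolan-2-one
Conditions: TESCl (2.2 equiv), imidazole, DMF, 0 °C → rt
Reagents that add atoms: chlorotriethylsilane CC[Si](Cl)(CC)CC
Why: Silyl ether formation with TESCl/imidazole takes the primary and the secondary hydroxyl, while the tertiary α-hydroxyl on the quaternary carbon is too hindered and stays free for the later furanone closure; no stereocenter is touched.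

**Step 2**
Reactants: 3 (2Z)-3-methylpent-2-en-4-yn-1-ol
Product: 4 triethyl{[(2Z)-3-methylpent-2-en-4-yn-1-yl]oxy}silane
Conditions: TESCl, imidazole, CH2Cl2, 0 °C
Reagents that add atoms: chlorotriethylsilane CC[Si](Cl)(CC)CC
Why: Standard silylation of a primary allylic alcohol, which masks the acidic OH before acetylide formation and leaves the Z alkene untouched.

**Step 3**
Reactants: 4 triethyl{[(2Z)-3-methylpent-2-en-4-yn-1-yl]oxy}silane; 2 (3R,4R,5R)-3-hydroxy-3-methyl-4-(triethylsilyloxy)-5-[(triethylsilyloxy)methyl]oxolan-2-one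
Product: 8 (2R)-2-[(1R,2R)-2-hydroxy-1,3-bis(triethylsilyloxy)propyl]-2-methyl-5-[(2Z)-4-(triethylsilyloxy)but-2-en-2-yl]furan-3(2H)-one, via lithium acetylide 5 (not isolated), via alkynyl lactol 6 (not isolated), via hydroxy ynone 7 (not isolated)
Conditions: 4, n-BuLi, THF, −78 °C; 2 pre-treated with LiN(SiMe3)2 (1 equiv), −78 → −40 °C; AcOH; then Et2NH, EtOH, rt
Reagents that add atoms: none
Why: 1,2-Addition of the lithium acetylide to the non-enolisable lactone stops at the tetrahedral lactol, whose ring-chain tautomer is an α′-hydroxy ynone that the free tertiary C10 hydroxyl closes irreversibly by amine-mediated 5-endo-dig oxa-Michael addition to the 3(2H)-furanone, freeing the C8 hydroxyl; C9 and C10 come unchanged from the sugar and the Z alkene from 3.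

**Step 4**
Reactants: 8 (2R)-2-[(1R,2R)-2-hydroxy-1,3-bis(triethylsilyloxy)propyl]-2-methyl-5-[(2Z)-4-(triethylsilyloxy)but-2-en-2-yl]furan-3(2H)-one; 9 3-methylbutanoic acid (isovaleric acid)
Product: 10 (2S,3R)-3-[(2R)-2-methyl-3-oxo-5-[(2Z)-4-(triethylsilyloxy)but-2-en-2-yl]-2,3-dihydrofuran-2-yl]-1,3-bis(triethylsilyloxy)propan-2-yl 3-methylbutanoate
Conditions: PPh3, DIAD, toluene, 0 °C → rt
Reagents that add atoms: none
Why: Mitsunobu esterification, in which SN2 displacement of the oxyphosphonium by isovalerate inverts the D-ribo C8 centre (8R → 8S), so the ester is installed and the configuration corrected in the same step.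

**Step 5**
Reactants: 10 (2S,3R)-3-[(2R)-2-methyl-3-oxo-5-[(2Z)-4-(triethylsilyloxy)but-2-en-2-yl]-2,3-dihydrofuran-2-yl]-1,3-bis(triethylsilyloxy)propan-2-yl 3-methylbutanoate
Product: 11 (2R,3R)-3-[(2R)-2-methyl-3-oxo-5-[(2Z)-4-oxobut-2-en-2-yl]-2,3-dihydrofuran-2-yl]-1-oxo-3-(triethylsilyloxy)propan-2-yl 3-methylbutanoate (C8 spatially unchanged; the descriptor changes only through CIP priorities)
Conditions: (COCl)2, DMSO, CH2Cl2, −78 → −30 °C; then i-Pr2NEt, −78 → 0 °C
Reagents that add atoms: none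
Why: Swern oxidation with oxidative desilylation, in which the chlorosulfonium reagent cleaves the two primary triethylsilyl ethers and oxidises them in situ to the C6 enal and the C7 aldehyde while the hindered secondary C9 silyl ether survives; the cold, hindered-base conditions protect the Z enal and the α-acyloxy centre.

**Step 6**
Reactants: 11 (2R,3R)-3-[(2R)-2-methyl-3-oxo-5-[(2Z)-4-oxobut-2-en-2-yl]-2,3-dihydrofuran-2-yl]-1-oxo-3-(triethylsilyloxy)propan-2-yl 3-methylbutanoate; 12 methyl prop-2-ynoate (methyl propiolate)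
Product: 14 methyl (3RS,4S,5R)-3-hydroxy-2-methylidene-4-[(3-methylbutanoyl)oxy]-5-[(2R)-2-methyl-3-oxo-5-[(2Z)-4-oxobut-2-en-2-yl]-2,3-dihydrofuran-2-yl]-5-(triethylsilyloxy)pentanoate, via vinylalane 13 (not isolated)
Conditions: 12, i-Bu2AlH, NMO, THF, 0 °C; then 11 (1.0 equiv), −40 → 0 °C; Rochelle salt work-up
Reagents that add atoms: none
Why: Hydroalumination of the propiolate gives the α-aluminoacrylate (vinylalumination, a base-free route to a Morita–Baylis–Hillman-type adduct), which adds to the more electrophilic α-acyloxy aliphatic C7 aldehyde and not to the hindered β,β-disubstituted enal C6; the new C7 carbinol configuration is irrelevant because C7 becomes sp2 in step 7.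

**Step 7**
Reactants: 14 methyl (3RS,4S,5R)-3-hydroxy-2-methylidene-4-[(3-methylbutanoyl)oxy]-5-[(2R)-2-methyl-3-oxo-5-[(2Z)-4-oxobut-2-en-2-yl]-2,3-dihydrofuran-2-yl]-5-(triethylsilyloxy)pentanoate
Product: 15 methyl (2Z,4S,5R)-2-(bromomethyl)-4-[(3-methylbutanoyl)oxy]-5-[(2R)-2-methyl-3-oxo-5-[(2Z)-4-oxobut-2-en-2-yl]-2,3-dihydrofuran-2-yl]-5-(triethylsilyloxy)pent-2-enoate
Conditions: NBS, Me2S, CH2Cl2, −20 → 0 °C
Reagents that add atoms: N-bromosuccinimide O=C1CCC(=O)N1Br
Why: Corey–Kim-type activation of the allylic alcohol followed by SN2′ attack of bromide transposes it to the primary allylic bromide with the thermodynamically favoured Z trisubstituted enoate, under neutral conditions that tolerate the enal, the ester and the silyl ether.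

**Step 8**
Reactants: 15 methyl (2Z,4S,5R)-2-(bromomethyl)-4-[(3-methylbutanoyl)oxy]-5-[(2R)-2-methyl-3-oxo-5-[(2Z)-4-oxobut-2-en-2-yl]-2,3-dihydrofuran-2-yl]-5-(triethylsilyloxy)pent-2-enoate
Product: 18 lobatin B, via allylchromium 16 (not isolated), via 9-O-triethylsilyl-lobatin B 17 (not isolated)
Conditions: CrCl2 (8 equiv), DMF–THF, 0.002 M, slow addition, rt; then 1 M HCl aq, THF, rt
Reagents that add atoms: none
Why: Intramolecular Nozaki–Hiyama/Barbier-type 2-(alkoxycarbonyl)allylation, in which divalent chromium converts the bromide into an allylchromium whose γ-carbon C7 (an aldehyde carbon two steps earlier, now an acrylate β-carbanion or homoenolate equivalent) attacks the aldehyde carbon C6 through a closed six-membered transition state; the equilibrating allylchromium is expected to react through the chair with both ring bonds pseudo-equatorial (anti adduct, hence 6,7-trans lactone) on the face set by the C8 centre and the rigid furanone-bridged tether (6R,7S), the chromium alkoxide lactonises onto the methyl ester, and the acidic quench removes the C9 silyl ether.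

**Compound list**
1 | 2-C-methyl-D-ribono-1,4-lactone, (3R,4R,5R)-3,4-dihydroxy-5-(hydroxymethyl)-3-methyloxolan-2-one | O=C1O[C@H](CO)[C@@H](O)[C@@]1(C)O | starting material
2 | (3R,4R,5R)-3-hydroxy-3-methyl-4-(triethylsilyloxy)-5-[(triethylsilyloxy)methyl]oxolan-2-one | O=C1O[C@H](CO[Si](CC)(CC)CC)[C@@H](O[Si](CC)(CC)CC)[C@@]1(C)O | intermediate
3 | (2Z)-3-methylpent-2-en-4-yn-1-ol | OC/C=C(/C)C#C | starting material
4 | triethyl{[(2Z)-3-methylpent-2-en-4-yn-1-yl]oxy}silane | CC[Si](CC)(CC)OC/C=C(/C)C#C | intermediate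
5 | lithium (3Z)-3-methyl-5-(triethylsilyloxy)pent-3-en-1-yn-1-ide (lithium acetylide of 4) | CC[Si](CC)(CC)OC/C=C(/C)C#C[Li] | intermediate
6 | (3R,4R,5R)-3-methyl-2-[(3Z)-3-methyl-5-(triethylsilyloxy)pent-3-en-1-yn-1-yl]-4-(triethylsilyloxy)-5-[(triethylsilyloxy)methyl]oxolane-2,3-diol (alkynyl lactol, anomer mixture) | OC1(C#C/C(C)=C\CO[Si](CC)(CC)CC)O[C@H](CO[Si](CC)(CC)CC)[C@@H](O[Si](CC)(CC)CC)[C@@]1(C)O | intermediate
7 | (2Z,7R,8R,9R)-7,9-dihydroxy-3,7-dimethyl-1,8,10-tris(triethylsilyloxy)dec-2-en-4-yn-6-one (open-chain hydroxy ynone tautomer of 6) | CC[Si](CC)(CC)OC/C=C(/C)C#CC(=O)[C@](C)(O)[C@H](O[Si](CC)(CC)CC)[C@H](O)CO[Si](CC)(CC)CC | intermediate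
8 | (2R)-2-[(1R,2R)-2-hydroxy-1,3-bis(triethylsilyloxy)propyl]-2-methyl-5-[(2Z)-4-(triethylsilyloxy)but-2-en-2-yl]furan-3(2H)-one (C8 R, C9 R, C10 R) | CC[Si](CC)(CC)OC/C=C(/C)C1=CC(=O)[C@](C)(O1)[C@H](O[Si](CC)(CC)CC)[C@H](O)CO[Si](CC)(CC)CC | intermediate
9 | 3-methylbutanoic acid (isovaleric acid) | CC(C)CC(=O)O | starting material
10 | (2S,3R)-3-[(2R)-2-methyl-3-oxo-5-[(2Z)-4-(triethylsilyloxy)but-2-en-2-yl]-2,3-dihydrofuran-2-yl]-1,3-bis(triethylsilyloxy)propan-2-yl 3-methylbutanoate (C8 S, C9 R, C10 R) | CC[Si](CC)(CC)OC/C=C(/C)C1=CC(=O)[C@](C)(O1)[C@H](O[Si](CC)(CC)CC)[C@@H](OC(=O)CC(C)C)CO[Si](CC)(CC)CC | intermediate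
11 | (2R,3R)-3-[(2R)-2-methyl-3-oxo-5-[(2Z)-4-oxobut-2-en-2-yl]-2,3-dihydrofuran-2-yl]-1-oxo-3-(triethylsilyloxy)propan-2-yl 3-methylbutanoate (dialdehyde) | O=C/C=C(/C)C1=CC(=O)[C@](C)(O1)[C@H](O[Si](CC)(CC)CC)[C@@H](OC(=O)CC(C)C)C=O | intermediate
12 | methyl prop-2-ynoate (methyl propiolate) | C#CC(=O)OC | starting material
13 | [1-(methoxycarbonyl)ethenyl]bis(2-methylpropyl)aluminium (vinylalane) | C=C(C(=O)OC)[Al](CC(C)C)CC(C)C | intermediate
14 | methyl (3RS,4S,5R)-3-hydroxy-2-methylidene-4-[(3-methylbutanoyl)oxy]-5-[(2R)-2-methyl-3-oxo-5-[(2Z)-4-oxobut-2-en-2-yl]-2,3-dihydrofuran-2-yl]-5-(triethylsilyloxy)pentanoate | O=C/C=C(/C)C1=CC(=O)[C@](C)(O1)[C@H](O[Si](CC)(CC)CC)[C@@H](OC(=O)CC(C)C)C(O)C(=C)C(=O)OC | intermediate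
15 | methyl (2Z,4S,5R)-2-(bromomethyl)-4-[(3-methylbutanoyl)oxy]-5-[(2R)-2-methyl-3-oxo-5-[(2Z)-4-oxobut-2-en-2-yl]-2,3-dihydrofuran-2-yl]-5-(triethylsilyloxy)pent-2-enoate | O=C/C=C(/C)C1=CC(=O)[C@](C)(O1)[C@H](O[Si](CC)(CC)CC)[C@@H](OC(=O)CC(C)C)/C=C(\CBr)C(=O)OC | intermediate
16 | allylchromium dichloride from 15 (chromium on the former CH2Br carbon, solvent ligands omitted) | O=C/C=C(/C)C1=CC(=O)[C@](C)(O1)[C@H](O[Si](CC)(CC)CC)[C@@H](OC(=O)CC(C)C)/C=C(\C[Cr](Cl)Cl)C(=O)OC | intermediate
17 | 9-O-triethylsilyl-lobatin B (4Z,6R,7S,8S,9R,10R) | C=C1C(=O)O[C@@H]2/C=C(/C)C3=CC(=O)[C@](C)(O3)[C@H](O[Si](CC)(CC)CC)[C@@H](OC(=O)CC(C)C)[C@@H]12 | intermediate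
18 | lobatin B (4Z,6R,7S,8S,9R,10R) | C=C1C(=O)O[C@@H]2/C=C(/C)C3=CC(=O)[C@](C)(O3)[C@H](O)[C@@H](OC(=O)CC(C)C)[C@@H]12 | target

**Totals and risks**
Total step count: 8. Longest linear sequence: 7 steps (steps 1, 3, 4, 5, 6, 7, 8, from 1).

Step 8 (ring closure; wrong C6/C7 diastereomer, oligomers, or no reaction). The acyclic preference of Z-bromides is for the syn adduct, so the trans outcome rests on allylchromium equilibration and on the tether; this is the largest uncertainty of the route. The fallback generates the nucleophile without a halide and without chromium. It sets out from 14, which is acetylated (Ac2O, pyridine, 0 °C) to the allylic acetate F1. With Pd(PPh3)4 (cat.) and InI in THF at high dilution, F1 gives a π-allylpalladium species that is transmetallated to an allylindium, and this adds to the C6 aldehyde through a tight cyclic transition state under neutral conditions and lactonises. The route is rejoined at 17, and the acidic treatment of step 8 then gives 18.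

Step 4 (Mitsunobu inversion at the hindered C8 carbinol with a weakly acidic aliphatic acid; elimination or retention through neighbouring-group participation). The fallback inverts by oxidation and reduction. It sets out from 8, which is oxidised with Dess–Martin periodinane to the C8 ketone F2. NaBH4 in MeOH at −40 °C should then deliver hydride under polar Felkin–Anh control (anti to the non-chelating C9–OSiEt3 bond) to give the (8S)-alcohol F3. Esterification of F3 with 9 (DCC, DMAP, CH2Cl2) returns to the route at 10.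

Step 6 (over-addition to the enal, or migration of the isovalerate to the adjacent aluminium alkoxide). The fallback replaces the stoichiometric vinylalane by an amine-catalysed Morita–Baylis–Hillman reaction. It sets out from 11, treated with methyl acrylate and 3-hydroxyquinuclidine (cat.) in MeOH at rt, and comes back at 14. β,β-Disubstituted enals do not take part in this reaction and no metal alkoxide is formed next to the ester; the cost is a slow reaction under mildly basic conditions. It makes no new compound.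

**Further compounds**
F1 | step 8 | methyl (3RS,4S,5R)-3-acetoxy-2-methylidene-4-[(3-methylbutanoyl)oxy]-5-[(2R)-2-methyl-3-oxo-5-[(2Z)-4-oxobut-2-en-2-yl]-2,3-dihydrofuran-2-yl]-5-(triethylsilyloxy)pentanoate | O=C/C=C(/C)C1=CC(=O)[C@](C)(O1)[C@H](O[Si](CC)(CC)CC)[C@@H](OC(=O)CC(C)C)C(OC(C)=O)C(=C)C(=O)OC
F2 | step 4 | (2R)-2-methyl-2-[(1S)-2-oxo-1,3-bis(triethylsilyloxy)propyl]-5-[(2Z)-4-(triethylsilyloxy)but-2-en-2-yl]furan-3(2H)-one (C8 ketone of 8) | CC[Si](CC)(CC)OC/C=C(/C)C1=CC(=O)[C@](C)(O1)[C@H](O[Si](CC)(CC)CC)C(=O)CO[Si](CC)(CC)CC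
F3 | step 4 | (2R)-2-[(1R,2S)-2-hydroxy-1,3-bis(triethylsilyloxy)propyl]-2-methyl-5-[(2Z)-4-(triethylsilyloxy)but-2-en-2-yl]furan-3(2H)-one (C8 epimer of 8) | CC[Si](CC)(CC)OC/C=C(/C)C1=CC(=O)[C@](C)(O1)[C@H](O[Si](CC)(CC)CC)[C@@H](O)CO[Si](CC)(CC)CC
F0 | step 6 | none | none
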